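The cyclohexane ring is numbered C1 (quaternary carbinol), C2 (CHOH beside the C3–C4 methylenes), C5 (CHOBz), C6 (CHOH) and C7 (exocyclic CH2). With C1 as a ketone, C5(O)–C6–C1(=O) is an aldol unit, and the cis C2/C6 oxygens can be tied by one carbon, so that C2–C1–C6 becomes a 1,3-dioxan-5-one. The carbocycle is closed by a proline-catalysed intramolecular aldol (C5–C6 bond) of (R)-3-(5-oxo-1,3-dioxan-4-yl)propanal, which is unveiled by ozonolytic C=C cleavage of a cyclopentene formal. One operation builds the ring as a bridged 2,4-dioxabicyclo[3.3.1]nonan-9-one and sets C5 and C6 from C2. The rigid bridge then steers C7 onto C1.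

Key step: step 5

Step 1
Reactants: 1 2-iodocyclopent-2-en-1-one
Product: 2 (R)-2-iodocyclopent-2-en-1-ol
Conditions: (S)-2-methyl-CBS-oxazaborolidine (10 mol %), BH3·SMe2, THF, −20 °C; MeOH quench
Reagents that add atoms: none
Why: Corey–Bakshi–Shibata reduction, in which the α-iodovinyl side acts as the large group, so the (S)-oxazaborolidine should deliver hydride to the face that gives the (R)-allylic alcohol by clean 1,2-reduction; this sets C2 of the target.

Step 2
Reactants: 2 (R)-2-iodocyclopent-2-en-1-ol
Product: 3 (R)-2-(hydroxymethyl)cyclopent-2-en-1-ol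
Conditions: Bu3SnCH2OH (1.3 equiv), Pd(PPh3)4 (5 mol %), CuI (10 mol %), 1,4-dioxane, 90 °C
Reagents that add atoms: (tributylstannyl)methanol OC[Sn](CCCC)(CCCC)CCCC
Why: Stille cross-coupling (oxidative addition of zerovalent palladium into the vinyl C–I bond, transfer of the α-oxygenated CH2OH group from tin, reductive elimination) should hydroxymethylate the alkene carbon without touching the carbinol stereocentre; the new carbon becomes C6.

Step 3
Reactants: 3 (R)-2-(hydroxymethyl)cyclopent-2-en-1-ol
Product: 4 (7aR)-4,6,7,7a-tetrahydrocyclopenta[d][1,3]dioxine (methylene acetal of diol 3, double bond C4a=C5)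
Conditions: NaH (2.5 equiv), CH2Br2 (1.2 equiv), THF/DMF, 0 °C to rt, slow addition
Reagents that add atoms: dibromomethane BrCBr
Why: A double Williamson etherification should close the six-membered formal across the 1,3-diol under basic conditions that cannot ionise the allylic alcohol; a formaldehyde acetal adds no stereocentre and leaves only hydrogen on the concave side of the later bicycle.

Step 4
Reactants: 4 (7aR)-4,6,7,7a-tetrahydrocyclopenta[d][1,3]dioxine
Product: 5 (R)-3-(5-oxo-1,3-dioxan-4-yl)propanal
Conditions: O3, CH2Cl2/MeOH, NaHCO3, −78 °C; then Me2S, −78 °C to rt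
Reagents that add atoms: ozone [O-][O+]=O
Why: Ozonolysis of the only C=C bond opens the cyclopentene, turning C4a into the dioxanone ketone (C1) and C5 into the aldehyde (target C5), while the stereocentre, now α to the ketone, is untouched under the neutral reductive work-up.

Step 5
Reactants: 5 (R)-3-(5-oxo-1,3-dioxan-4-yl)propanal
Product: 7 (1R,5S,6R)-6-hydroxy-2,4-dioxabicyclo[3.3.1]nonan-9-one, via proline enamine 6 (not isolated)
Conditions: L-proline (30 mol %), DMSO (0.05 M), 20 °C
Reagents that add atoms: none
Why: L-Proline condenses with the ketone of 5 on its unsubstituted α-carbon to give enamine 6, whose carbon C6 attacks the tethered aldehyde carbon C5 while the carboxylic acid hydrogen-bonds the aldehyde oxygen, and hydrolysis then releases 7 and the catalyst; the closest known reaction types are the proline-catalysed intramolecular (Hajos–Parrish-type) aldol and the proline aldol of 1,3-dioxan-5-ones. The carbocycle, the only ring formed, is closed in a 6-(enolendo)-exo-trig mode, which completes the 2,4-dioxabicyclo[3.3.1]nonane frame. C6 is controlled by C2: the three-carbon tether sits axial on the dioxane chair and can reach only the same face of the enamine, so the C2 and C6 oxygens must be cis. C5 is controlled by the hydrogen-bonded closed transition state, which turns the aldehyde oxygen toward the enamine nitrogen and should place the new hydroxyl axial on the new ring, anti to the C6 oxygen. The step needs regioselective enamine use and retention of configuration at C2: the enamine on the C2 side cannot cyclise (it would give a four-membered ring), L-proline is the matched antipode for the (R)-substrate so that any C2-epimerised substrate should react slowly, and the product cannot enolise because its α-carbons are bridgeheads.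

Step 6
Reactants: 7 (1R,5S,6R)-6-hydroxy-2,4-dioxabicyclo[3.3.1]nonan-9-one
Product: 8 (1R,5S,6R)-9-oxo-2,4-dioxabicyclo[3.3.1]nonan-6-yl benzoate
Conditions: BzCl, pyridine, DMAP (cat.), CH2Cl2, 0 °C
Reagents that add atoms: benzoyl chloride O=C(Cl)c1ccccc1
Why: DMAP-catalysed acylation of the secondary alcohol installs the C5 benzoate and blocks retro-aldol; the β-acyloxy ketone should neither eliminate nor epimerise because enolisation toward a bridgehead is forbidden (Bredt's rule).

Step 7
Reactants: 8 (1R,5S,6R)-9-oxo-2,4-dioxabicyclo[3.3.1]nonan-6-yl benzoate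
Product: 9 (1R,5S,6R,9S)-spiro[2,4-dioxabicyclo[3.3.1]nonane-9,2'-oxiran]-6-yl benzoate (oxirane oxygen on the side of the C6–C8 bridge, syn to the benzoate; oxirane CH2 on the side of the O–CH2–O bridge)
Conditions: Me3S+ I−, n-BuLi, THF, −10 °C; then 8, −40 to 0 °C
Reagents that add atoms: trimethylsulfonium iodide C[S+](C)C.[I-]
Why: Corey–Chaykovsky epoxidation of a non-enolisable ketone, in which the ylide should attack C1 along the axial direction of the dioxanone ring (flanked only by ring oxygens) because the other face is screened by the axial C5 benzoate and the axial C3–H; this places C7 cis to the C2/C6 oxygens and sets C1.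

Step 8
Reactants: 9 (1R,5S,6R,9S)-spiro[2,4-dioxabicyclo[3.3.1]nonane-9,2'-oxiran]-6-yl benzoate
Product: 10 [(1R,5S,6R,9S)-6-(benzoyloxy)-9-hydroxy-2,4-dioxabicyclo[3.3.1]nonan-9-yl]methyl benzoate
Conditions: PhCO2H (3 equiv), PhCO2Cs (0.2 equiv), DMF, 80 °C
Reagents that add atoms: benzoic acid O=C(O)c1ccccc1
Why: Carboxylate opening of a 2,2-disubstituted epoxide by SN2 attack at its CH2 terminus should give the primary benzoate and the tertiary alcohol with C1 unchanged, since the C1–O bond is not broken and ionisation at C1 is disfavoured by the two flanking C–O bonds.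

Step 9
Reactants: 10 [(1R,5S,6R,9S)-6-(benzoyloxy)-9-hydroxy-2,4-dioxabicyclo[3.3.1]nonan-9-yl]methyl benzoate
Product: 11 [(1S,2S,3R,6R)-3-(benzoyloxy)-1,2,6-trihydroxycyclohexyl]methyl benzoate (CNP0264996.1)
Conditions: BCl3 (3 equiv), CH2Cl2, −78 to −30 °C; then aq. NaHCO3
Reagents that add atoms: none
Why: Lewis-acid cleavage of the strained bridging methylene acetal is a standard formal deprotection that should tolerate benzoates at low temperature and touches no stereocentre; the freed triol relaxes to the chair with C2–OH, C5–OBz and C6–OH equatorial.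

Compound list
1 | 2-iodocyclopent-2-en-1-one | O=C1CCC=C1I | starting material
2 | (R)-2-iodocyclopent-2-en-1-ol | O[C@@H]1CCC=C1I | intermediate
3 | (R)-2-(hydroxymethyl)cyclopent-2-en-1-ol | O[C@@H]1CCC=C1CO | intermediate
4 | (7aR)-4,6,7,7a-tetrahydrocyclopenta[d][1,3]dioxine | C1C[C@H]2OCOCC2=C1 | intermediate
5 | (R)-3-(5-oxo-1,3-dioxan-4-yl)propanal | O=CCC[C@H]1OCOCC1=O | intermediate
6 | (S)-1-[(R)-4-(3-oxopropyl)-4H-1,3-dioxin-5-yl]pyrrolidine-2-carboxylic acid (proline enamine, not isolated) | O=CCC[C@H]1OCOC=C1N1CCC[C@H]1C(=O)O | intermediate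
7 | (1R,5S,6R)-6-hydroxy-2,4-dioxabicyclo[3.3.1]nonan-9-one | O=C1[C@H]2CC[C@@H](O)[C@@H]1OCO2 | intermediate
8 | (1R,5S,6R)-9-oxo-2,4-dioxabicyclo[3.3.1]nonan-6-yl benzoate | O=C1[C@H]2CC[C@@H](OC(=O)c3ccccc3)[C@@H]1OCO2 | intermediate
9 | (1R,5S,6R,9S)-spiro[2,4-dioxabicyclo[3.3.1]nonane-9,2'-oxiran]-6-yl benzoate | C1O[C@]12[C@H]3CC[C@@H](OC(=O)c4ccccc4)[C@@H]2OCO3 | intermediate
10 | [(1R,5S,6R,9S)-6-(benzoyloxy)-9-hydroxy-2,4-dioxabicyclo[3.3.1]nonan-9-yl]methyl benzoate | O=C(OC[C@]1(O)[C@H]2CC[C@@H](OC(=O)c3ccccc3)[C@@H]1OCO2)c1ccccc1 | intermediate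
11 | [(1S,2S,3R,6R)-3-(benzoyloxy)-1,2,6-trihydroxycyclohexyl]methyl benzoate | O=C(OC[C@]1(O)[C@H](O)CC[C@@H](OC(=O)c2ccccc2)[C@@H]1O)c1ccccc1 | target

Total step count: 9. Longest linear sequence: 9 steps (1 → 11).

Steps most likely to fail

Step 5. The ring closure may show weak facial control at the aldehyde carbon, so that the hydroxyl ends equatorial (cis to the C6 oxygen). Partial loss of configuration at C2 through the competing enamine before closure is the second risk. The fallback uses the C5 epimer instead of fighting it. It sets out from 5: the same closure is run and the epimeric ketol (1R,5S,6S)-6-hydroxy-2,4-dioxabicyclo[3.3.1]nonan-9-one F1 is collected. A Mitsunobu esterification of F1 with benzoic acid (PPh3, DIAD, THF, 0 °C) should invert C5 while installing the benzoate, with base-induced elimination through the ketone excluded by the bridgehead α-carbon. The route is rejoined at 8.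

Step 7. The ylide, or the intermediate alkoxide that lies 1,3-syn-axial to the ester, may attack the C5 benzoate (acyl transfer or debenzoylation) in competition with epoxide closure. The fallback introduces that benzoate only after the carbanion chemistry and sets out from 7. Silylation (TBSOTf, 2,6-lutidine, CH2Cl2, −78 °C) should give (1R,5S,6R)-6-[(tert-butyldimethylsilyl)oxy]-2,4-dioxabicyclo[3.3.1]nonan-9-one F2. Corey–Chaykovsky epoxidation as in step 7 should give tert-butyldimethyl[(1R,5S,6R,9S)-spiro[2,4-dioxabicyclo[3.3.1]nonane-9,2'-oxiran]-6-yloxy]silane F3. Benzoate opening as in step 8 should give [(1R,5S,6R,9S)-6-[(tert-butyldimethylsilyl)oxy]-9-hydroxy-2,4-dioxabicyclo[3.3.1]nonan-9-yl]methyl benzoate F4. HF·pyridine (THF, 0 °C) should free the secondary hydroxyl in [(1R,5S,6R,9S)-6,9-dihydroxy-2,4-dioxabicyclo[3.3.1]nonan-9-yl]methyl benzoate F5. BzCl/pyridine/DMAP should then acylate the secondary alcohol only, and the route is rejoined at 10.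

Step 9. Cleavage of the formal may be incomplete, or the Lewis acid may cause acyl migration or loss of an ester. The fallback removes the acetal before the primary ester exists and sets out from 9. Aqueous acid (HClO4, THF/H2O, 40 °C) should open the oxirane at its CH2 terminus with water and hydrolyse the strained formal in the same flask, giving (1R,2S,3S,4R)-2,3,4-trihydroxy-3-(hydroxymethyl)cyclohexyl benzoate F6. Selective benzoylation of the primary hydroxyl (BzCl 1.05 equiv, 2,4,6-collidine, CH2Cl2, −40 °C) should then give 11.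

Further compounds
F1 | step 5 | (1R,5S,6S)-6-hydroxy-2,4-dioxabicyclo[3.3.1]nonan-9-one | O=C1[C@H]2CC[C@H](O)[C@@H]1OCO2
F2 | step 7 | (1R,5S,6R)-6-[(tert-butyldimethylsilyl)oxy]-2,4-dioxabicyclo[3.3.1]nonan-9-one | O=C1[C@H]2CC[C@@H](O[Si](C)(C)C(C)(C)C)[C@@H]1OCO2
F3 | step 7 | tert-butyldimethyl[(1R,5S,6R,9S)-spiro[2,4-dioxabicyclo[3.3.1]nonane-9,2'-oxiran]-6-yloxy]silane | C1O[C@]12[C@H]3CC[C@@H](O[Si](C)(C)C(C)(C)C)[C@@H]2OCO3
F4 | step 7 | [(1R,5S,6R,9S)-6-[(tert-butyldimethylsilyl)oxy]-9-hydroxy-2,4-dioxabicyclo[3.3.1]nonan-9-yl]methyl benzoate | O=C(OC[C@]1(O)[C@H]2CC[C@@H](O[Si](C)(C)C(C)(C)C)[C@@H]1OCO2)c1ccccc1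
F5 | step 7 | [(1R,5S,6R,9S)-6,9-dihydroxy-2,4-dioxabicyclo[3.3.1]nonan-9-yl]methyl benzoate | O=C(OC[C@]1(O)[C@H]2CC[C@@H](O)[C@@H]1OCO2)c1ccccc1
F6 | step 9 | (1R,2S,3S,4R)-2,3,4-trihydroxy-3-(hydroxymethyl)cyclohexyl benzoate | OC[C@]1(O)[C@H](O)CC[C@@H](OC(=O)c2ccccc2)[C@@H]1O
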